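**Plan**

1. Retrosynthesis: the carbinol C–H and the C3 methyl go back to an aryl ketone and a formyl group. The ring bond C2–C3 is then cut while the formyl oxygen returns to C2, which turns the 2‑aryl‑oxolane‑3‑carbaldehyde into a 2‑aryl‑4,5‑dihydro‑1,3‑dioxepine. Last, the C5–alkenyl bond (Heck) and the two acetal C–O bonds of that dioxepine are cut.
2. Enabling feature: ring carbon C2 is benzylic and bound to the ring oxygen (a latent aryl‑stabilised oxocarbenium ion), and its neighbour C3 carries a one‑carbon branch (CH3 = reduced CHO). O1–C2/C3–CHO is the [1,3] O→C isomer of the seven‑membered cyclic vinyl acetal O–CH(Ar)–O–CH=CH.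
3. Forward order: seven‑membered acetal ring from butenediol and veratraldehyde → Heck attachment of the second aryl unit as a 1‑arylvinyl group → ring contraction 7→5 to the oxolane → C=CH2 to C=O to CH–OH → CHO to CH3.
4. Stereochemistry: C4 from the asymmetric Heck reaction; C2 relayed from C4 in the ring contraction (2,4‑trans); C3 by epimerisation driven by closure of a cis‑fused lactol (3,4‑cis); the carbinol centre by CBS reduction (reagent control).

Key step: step 4

Assumption: the (R)‑t‑Bu‑PHOX/Pd catalyst of step 3 is taken to deliver the (5S)‑dioxepine; if its sense of induction proves opposite, the (S)‑ligand is used and nothing else changes.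

**Route**

Step 1
Reactants: 1 (Z)-but-2-ene-1,4-diol; 2 3,4-dimethoxybenzaldehyde
Product: 3 2-(3,4-dimethoxyphenyl)-4,7-dihydro-1,3-dioxepine
Conditions: p‑TsOH·H2O (cat.), toluene, reflux, Dean–Stark
Reagents that add atoms: none
Why: Acid‑catalysed acetalisation with azeotropic removal of water; the cis geometry of the diol closes the seven‑membered ring, and C2 lies on a mirror plane, so no stereocentre arises.

Step 2
Reactants: 4 1-(3,4-dimethoxyphenyl)ethan-1-one
Product: 5 1-(3,4-dimethoxyphenyl)ethenyl trifluoromethanesulfonate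
Conditions: KHMDS, THF, −78 °C; then PhNTf2, −78 to 0 °C
Reagents that add atoms: N-phenylbis(trifluoromethanesulfonimide), O=S(=O)(N(c1ccccc1)S(=O)(=O)C(F)(F)F)C(F)(F)F
Why: O‑sulfonylation of the potassium enolate (enol triflate formation); the methyl ketone has a single enolisable position.

Step 3
Reactants: 3 2-(3,4-dimethoxyphenyl)-4,7-dihydro-1,3-dioxepine (3 equiv); 5 1-(3,4-dimethoxyphenyl)ethenyl trifluoromethanesulfonate
Product: 6 (5S)-2-(3,4-dimethoxyphenyl)-5-[1-(3,4-dimethoxyphenyl)ethenyl]-4,5-dihydro-1,3-dioxepine (both C2 epimers)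
Conditions: Pd2(dba)3·CHCl3 (3 mol %), (R)‑t‑Bu‑PHOX (7 mol %), i‑Pr2NEt, THF, 65 °C
Reagents that add atoms: none
Why: Enantioselective intermolecular Heck reaction (cationic Pd/phosphinooxazoline pathway) on a cyclic cis‑olefin: syn carbopalladation at one enantiotopic alkene carbon sets C5 under ligand control, and syn β‑hydride elimination is possible only toward C7, which places the double bond as the enol ether; C2 needs no control because it is planarised in step 4.

Step 4
Reactants: 6 (5S)-2-(3,4-dimethoxyphenyl)-5-[1-(3,4-dimethoxyphenyl)ethenyl]-4,5-dihydro-1,3-dioxepine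
Product: 8 (2S,3R,4S)-2-(3,4-dimethoxyphenyl)-3-(dimethoxymethyl)-4-[1-(3,4-dimethoxyphenyl)ethenyl]oxolane, via oxolane-3-carbaldehyde 7 (not isolated)
Conditions: Me3SiOTf (0.3 equiv), 2,6‑di‑tert‑butyl‑4‑methylpyridine (0.4 equiv), CH2Cl2, −78 °C; then MeOSiMe3 (3 equiv), −78 to −40 °C; Et3N quench
Reagents that add atoms: methoxytrimethylsilane, CO[Si](C)(C)C
Why: Me3SiOTf ionises the vinyl acetal at the C2–O1 bond (O1 = enol‑ether oxygen), giving an (E)‑aryl‑oxocarbenium ion and a silyl enol ether that remain joined through O3–C4–C5; the enol carbon C6 then bonds to C2, so the seven‑membered ring loses C7–O1 as the formyl group and the oxolane remains (formal [1,3] O‑to‑C shift). The closest known reaction type is the Lewis‑acid‑mediated ring contraction of 4,5‑dihydro‑1,3‑dioxepines to 2,3,4‑trisubstituted oxolane‑3‑carbaldehydes, a Petasis–Ferrier/Mukaiyama–Prins‑type process. The oxolane closes in a 5‑(enolexo)‑endo‑trig mode, which is tolerated because the electrophile is an oxocarbenium ion. C5 of 6 (C4 of the product) is the controlling element: allylic 1,3‑strain keeps its hydrogen in the enol plane, so the tether and the arylvinyl group lie on opposite faces and C3 should form trans to C4, while the (E)‑oxocarbenium ion in the synclinal, ion‑paired arrangement should place the C2 aryl cis to the formyl group and therefore trans to the C4 substituent; the acetal centre of 6 is planarised, so both C2 epimers converge. The step needs C‑attack by the enol carbon and not Prins capture of the cation by the electron‑rich 1‑arylvinyl group; the enol carbon is held next to C2 by the ring that has just opened, and low temperature with a hindered pyridine should suppress the slower alkene pathway and acid‑induced ionisation of the styrene. Aldehyde 7 is acetalised in the same flask by MeOSiMe3 under the same silyl triflate catalysis so that the ketone of step 5 can be reduced alone in step 6; the C3 configuration is not critical here because step 7 corrects it.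

Step 5
Reactants: 8 (2S,3R,4S)-2-(3,4-dimethoxyphenyl)-3-(dimethoxymethyl)-4-[1-(3,4-dimethoxyphenyl)ethenyl]oxolane
Product: 9 (3,4-dimethoxyphenyl)[(3R,4R,5S)-5-(3,4-dimethoxyphenyl)-4-(dimethoxymethyl)oxolan-3-yl]methanone
Conditions: OsO4 (2 mol %), NaIO4 (4 equiv), 2,6‑lutidine (2 equiv), 1,4‑dioxane/H2O 3:1, rt
Reagents that add atoms: osmium tetroxide (catalytic oxygen carrier), O=[Os](=O)(=O)=O; sodium periodate, [Na+].[O-]I(=O)(=O)=O
Why: Lemieux–Johnson oxidation: osmylation of the only alkene and periodate cleavage of the diol give the aryl ketone; lutidine buffering protects the acetal, and C4 has no drive to epimerise because the acyl group is already trans to the C3 substituent.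

Step 6
Reactants: 9 (3,4-dimethoxyphenyl)[(3R,4R,5S)-5-(3,4-dimethoxyphenyl)-4-(dimethoxymethyl)oxolan-3-yl]methanone
Product: 10 (R)-(3,4-dimethoxyphenyl)[(3R,4R,5S)-5-(3,4-dimethoxyphenyl)-4-(dimethoxymethyl)oxolan-3-yl]methanol
Conditions: (S)‑2‑methyl‑CBS‑oxazaborolidine (0.3 equiv), BH3·SMe2 (1.0 equiv), THF, −20 °C; MeOH quench
Reagents that add atoms: none
Why: Corey–Bakshi–Shibata reduction under reagent control: with the aryl group as the large substituent the (S)‑catalyst should deliver hydride to the face that gives the (R)‑carbinol, as it does for aryl alkyl ketones; the conditions are non‑basic, so C4 is not enolised.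

Step 7
Reactants: 10 (R)-(3,4-dimethoxyphenyl)[(3R,4R,5S)-5-(3,4-dimethoxyphenyl)-4-(dimethoxymethyl)oxolan-3-yl]methanol
Product: 13 (3R,3aR,6S,6aS)-3,6-bis(3,4-dimethoxyphenyl)tetrahydro-1H,3H-furo[3,4-c]furan-1-ol (anomers), via trans hydroxy aldehyde 11 (not isolated), via cis hydroxy aldehyde 12 (not isolated)
Conditions: PPTS (cat.), acetone/H2O 10:1, 40 °C; then DBU (0.2 equiv), CH2Cl2, rt
Reagents that add atoms: water, O
Why: Mild acetal hydrolysis frees aldehyde 11, whose formyl group is trans to the carbinol side chain; DBU equilibrates C3 through the enolate, and only the 3,4‑cis epimer 12 can close to the cis‑fused γ‑lactol, which drains the equilibrium and sets C3 (thermodynamic trapping by hemiacetal formation), while C2 and C4 are not enolisable.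

Step 8
Reactants: 13 (3R,3aR,6S,6aS)-3,6-bis(3,4-dimethoxyphenyl)tetrahydro-1H,3H-furo[3,4-c]furan-1-ol
Product: 14 N'-[(E)-{(2S,3R,4R)-2-(3,4-dimethoxyphenyl)-4-[(R)-(3,4-dimethoxyphenyl)(hydroxy)methyl]oxolan-3-yl}methylidene]-4-methylbenzenesulfonohydrazide
Conditions: TsNHNH2 (1.2 equiv), MeOH, rt
Reagents that add atoms: 4-methylbenzenesulfonohydrazide, Cc1ccc(cc1)S(=O)(=O)NN
Why: The lactol reacts through its open hydroxy aldehyde form in a hydrazone condensation under neutral conditions, so the C3 centre just set is retained.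

Step 9
Reactants: 14 N'-[(E)-{(2S,3R,4R)-2-(3,4-dimethoxyphenyl)-4-[(R)-(3,4-dimethoxyphenyl)(hydroxy)methyl]oxolan-3-yl}methylidene]-4-methylbenzenesulfonohydrazide
Product: 15 (R)-(3,4-dimethoxyphenyl)[(3R,4S,5S)-5-(3,4-dimethoxyphenyl)-4-methyloxolan-3-yl]methanol (target)
Conditions: catecholborane (3 equiv), CHCl3, 0 °C to rt; then NaOAc·3H2O (3 equiv), reflux
Reagents that add atoms: none
Why: Caglioti‑type tosylhydrazone reduction in its catecholborane variant: hydroboration of C=N, acetate‑induced loss of sulfinate and then of N2 from the diazene turn CH=N into CH3 under near‑neutral, non‑cationic conditions, so C3, the benzylic carbinol and the benzylic ring ether should stay untouched.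

**Compound list**

1 | (Z)-but-2-ene-1,4-diol | OC/C=C\CO | starting material
2 | 3,4-dimethoxybenzaldehyde | COc1ccc(C=O)cc1OC | starting material
3 | 2-(3,4-dimethoxyphenyl)-4,7-dihydro-1,3-dioxepine | COc1ccc(C2OCC=CCO2)cc1OC | intermediate
4 | 1-(3,4-dimethoxyphenyl)ethan-1-one | CC(=O)c1ccc(OC)c(OC)c1 | starting material
5 | 1-(3,4-dimethoxyphenyl)ethenyl trifluoromethanesulfonate | C=C(OS(=O)(=O)C(F)(F)F)c1ccc(OC)c(OC)c1 | intermediate
6 | (5S)-2-(3,4-dimethoxyphenyl)-5-[1-(3,4-dimethoxyphenyl)ethenyl]-4,5-dihydro-1,3-dioxepine (C2 epimers) | COc1ccc(C2OC[C@H](C(=C)c3ccc(OC)c(OC)c3)C=CO2)cc1OC | intermediate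
7 | (2S,3R,4S)-2-(3,4-dimethoxyphenyl)-4-[1-(3,4-dimethoxyphenyl)ethenyl]oxolane-3-carbaldehyde | COc1ccc([C@H]2OC[C@H](C(=C)c3ccc(OC)c(OC)c3)[C@H]2C=O)cc1OC | intermediate
8 | (2S,3R,4S)-2-(3,4-dimethoxyphenyl)-3-(dimethoxymethyl)-4-[1-(3,4-dimethoxyphenyl)ethenyl]oxolane | COc1ccc([C@H]2OC[C@H](C(=C)c3ccc(OC)c(OC)c3)[C@H]2C(OC)OC)cc1OC | intermediate
9 | (3,4-dimethoxyphenyl)[(3R,4R,5S)-5-(3,4-dimethoxyphenyl)-4-(dimethoxymethyl)oxolan-3-yl]methanone | COc1ccc([C@H]2OC[C@H](C(=O)c3ccc(OC)c(OC)c3)[C@H]2C(OC)OC)cc1OC | intermediate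
10 | (R)-(3,4-dimethoxyphenyl)[(3R,4R,5S)-5-(3,4-dimethoxyphenyl)-4-(dimethoxymethyl)oxolan-3-yl]methanol | COc1ccc([C@H]2OC[C@H]([C@@H](O)c3ccc(OC)c(OC)c3)[C@H]2C(OC)OC)cc1OC | intermediate
11 | (2S,3R,4R)-2-(3,4-dimethoxyphenyl)-4-[(R)-(3,4-dimethoxyphenyl)(hydroxy)methyl]oxolane-3-carbaldehyde (formyl trans to the side chain) | COc1ccc([C@H]2OC[C@H]([C@@H](O)c3ccc(OC)c(OC)c3)[C@H]2C=O)cc1OC | intermediate
12 | (2S,3S,4R)-2-(3,4-dimethoxyphenyl)-4-[(R)-(3,4-dimethoxyphenyl)(hydroxy)methyl]oxolane-3-carbaldehyde (formyl cis to the side chain) | COc1ccc([C@H]2OC[C@H]([C@@H](O)c3ccc(OC)c(OC)c3)[C@@H]2C=O)cc1OC | intermediate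
13 | (3R,3aR,6S,6aS)-3,6-bis(3,4-dimethoxyphenyl)tetrahydro-1H,3H-furo[3,4-c]furan-1-ol (cis‑fused, anomeric mixture) | COc1ccc([C@H]2OC[C@@H]3[C@H](c4ccc(OC)c(OC)c4)OC(O)[C@H]23)cc1OC | intermediate
14 | N'-[(E)-{(2S,3R,4R)-2-(3,4-dimethoxyphenyl)-4-[(R)-(3,4-dimethoxyphenyl)(hydroxy)methyl]oxolan-3-yl}methylidene]-4-methylbenzenesulfonohydrazide | COc1ccc([C@H]2OC[C@H]([C@@H](O)c3ccc(OC)c(OC)c3)[C@@H]2/C=N/NS(=O)(=O)c3ccc(C)cc3)cc1OC | intermediate
15 | (R)-(3,4-dimethoxyphenyl)[(3R,4S,5S)-5-(3,4-dimethoxyphenyl)-4-methyloxolan-3-yl]methanol | COc1ccc([C@H]2OC[C@H]([C@@H](O)c3ccc(OC)c(OC)c3)[C@@H]2C)cc1OC | target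

**Step count and risks**

Total steps: 9. Longest linear sequence: 8 (steps 1, 3–9 or 2, 3–9).

Steps most likely to fail:

Step 3. Enantioface discrimination in the carbopalladation may be weak with the α‑aryl alkenyl triflate, and Pd–H re‑addition may move the double bond. Fallback: from 3 and 5 a racemic Heck reaction (Pd(OAc)2, PPh3, Ag2CO3, MeCN, 60 °C) would give 6 together with its enantiomer (5R)-2-(3,4-dimethoxyphenyl)-5-[1-(3,4-dimethoxyphenyl)ethenyl]-4,5-dihydro-1,3-dioxepine F1. The racemate is taken through steps 4 and 5 unchanged, which adds the enantiomeric acetal (2R,3S,4R)-2-(3,4-dimethoxyphenyl)-3-(dimethoxymethyl)-4-[1-(3,4-dimethoxyphenyl)ethenyl]oxolane F2 and the enantiomeric ketone (3,4-dimethoxyphenyl)[(3S,4S,5R)-5-(3,4-dimethoxyphenyl)-4-(dimethoxymethyl)oxolan-3-yl]methanone F3. The (S)‑CBS reduction of step 6 then acts as a reagent‑controlled divergent reduction of the racemic ketone: both enantiomers should receive the (R)‑carbinol, giving 10 and the diastereomer (R)-(3,4-dimethoxyphenyl)[(3S,4S,5R)-5-(3,4-dimethoxyphenyl)-4-(dimethoxymethyl)oxolan-3-yl]methanol F4, which are separated by chromatography. The route is rejoined at 10.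

Step 4. The oxocarbenium ion may be captured by the electron‑rich 1‑arylvinyl group (Prins cyclisation) or that styrene may ionise and oligomerise, in competition with the ring contraction. Fallback: the aryl ketone is assembled after the ring contraction from a less nucleophilic alkene. From 3, the same asymmetric Heck reaction with 2‑methylprop‑1‑en‑1‑yl triflate would give (5R)-2-(3,4-dimethoxyphenyl)-5-(2-methylprop-1-en-1-yl)-4,5-dihydro-1,3-dioxepine F5. Ring contraction and acetalisation under the step 4 conditions would give (2S,3R,4R)-2-(3,4-dimethoxyphenyl)-3-(dimethoxymethyl)-4-(2-methylprop-1-en-1-yl)oxolane F6. Lemieux–Johnson cleavage would give (3R,4R,5S)-5-(3,4-dimethoxyphenyl)-4-(dimethoxymethyl)oxolane-3-carbaldehyde F7, whose formyl group is trans to the C4 substituent and so has no drive to epimerise. Addition of 3,4‑dimethoxyphenylmagnesium bromide (THF, −78 °C) would give the carbinol mixture (3,4-dimethoxyphenyl)[(3R,4R,5S)-5-(3,4-dimethoxyphenyl)-4-(dimethoxymethyl)oxolan-3-yl]methanol F8, and Dess–Martin oxidation returns the route to 9.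

Step 6. Facial selectivity may be poor because the α‑branched ring carbon competes with the aryl group as the large substituent, and the substrate bias may oppose the catalyst. Fallback: from 9, a substrate‑controlled hydride reduction (NaBH4, CeCl3, MeOH, −78 °C) would give 10 together with its carbinol epimer (S)-(3,4-dimethoxyphenyl)[(3R,4R,5S)-5-(3,4-dimethoxyphenyl)-4-(dimethoxymethyl)oxolan-3-yl]methanol F9, separated by chromatography. F9 is then inverted by a Mitsunobu reaction (4‑nitrobenzoic acid, PPh3, DIAD, THF, 0 °C) to (R)-(3,4-dimethoxyphenyl)[(3R,4R,5S)-5-(3,4-dimethoxyphenyl)-4-(dimethoxymethyl)oxolan-3-yl]methyl 4-nitrobenzoate F10, and methanolysis (K2CO3, MeOH) returns the route to 10.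

**Further compounds**

F1 | step 3 | (5R)-2-(3,4-dimethoxyphenyl)-5-[1-(3,4-dimethoxyphenyl)ethenyl]-4,5-dihydro-1,3-dioxepine | COc1ccc(C2OC[C@@H](C(=C)c3ccc(OC)c(OC)c3)C=CO2)cc1OC
F2 | step 3 | (2R,3S,4R)-2-(3,4-dimethoxyphenyl)-3-(dimethoxymethyl)-4-[1-(3,4-dimethoxyphenyl)ethenyl]oxolane | COc1ccc([C@@H]2OC[C@@H](C(=C)c3ccc(OC)c(OC)c3)[C@@H]2C(OC)OC)cc1OC
F3 | step 3 | (3,4-dimethoxyphenyl)[(3S,4S,5R)-5-(3,4-dimethoxyphenyl)-4-(dimethoxymethyl)oxolan-3-yl]methanone | COc1ccc([C@@H]2OC[C@@H](C(=O)c3ccc(OC)c(OC)c3)[C@@H]2C(OC)OC)cc1OC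
F4 | step 3 | (R)-(3,4-dimethoxyphenyl)[(3S,4S,5R)-5-(3,4-dimethoxyphenyl)-4-(dimethoxymethyl)oxolan-3-yl]methanol | COc1ccc([C@@H]2OC[C@@H]([C@@H](O)c3ccc(OC)c(OC)c3)[C@@H]2C(OC)OC)cc1OC
F5 | step 4 | (5R)-2-(3,4-dimethoxyphenyl)-5-(2-methylprop-1-en-1-yl)-4,5-dihydro-1,3-dioxepine | COc1ccc(C2OC[C@H](C=C(C)C)C=CO2)cc1OC
F6 | step 4 | (2S,3R,4R)-2-(3,4-dimethoxyphenyl)-3-(dimethoxymethyl)-4-(2-methylprop-1-en-1-yl)oxolane | COc1ccc([C@H]2OC[C@H](C=C(C)C)[C@H]2C(OC)OC)cc1OC
F7 | step 4 | (3R,4R,5S)-5-(3,4-dimethoxyphenyl)-4-(dimethoxymethyl)oxolane-3-carbaldehyde | COc1ccc([C@H]2OC[C@H](C=O)[C@H]2C(OC)OC)cc1OC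
F8 | step 4 | (3,4-dimethoxyphenyl)[(3R,4R,5S)-5-(3,4-dimethoxyphenyl)-4-(dimethoxymethyl)oxolan-3-yl]methanol (carbinol epimers) | COc1ccc([C@H]2OC[C@H](C(O)c3ccc(OC)c(OC)c3)[C@H]2C(OC)OC)cc1OC
F9 | step 6 | (S)-(3,4-dimethoxyphenyl)[(3R,4R,5S)-5-(3,4-dimethoxyphenyl)-4-(dimethoxymethyl)oxolan-3-yl]methanol | COc1ccc([C@H]2OC[C@H]([C@H](O)c3ccc(OC)c(OC)c3)[C@H]2C(OC)OC)cc1OC
F10 | step 6 | (R)-(3,4-dimethoxyphenyl)[(3R,4R,5S)-5-(3,4-dimethoxyphenyl)-4-(dimethoxymethyl)oxolan-3-yl]methyl 4-nitrobenzoate | COc1ccc([C@H]2OC[C@H]([C@@H](OC(=O)c3ccc(cc3)[N+](=O)[O-])c3ccc(OC)c(OC)c3)[C@H]2C(OC)OC)cc1OC
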